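## Structural features

The target is a daucane sesquiterpenoid ester: a bicyclo[5.3.0]decadiene in which cyclopentene ring A (C1–C2–C3–C4=C5) is fused through the C1–C5 bond to cycloheptene ring B (C5–C6–C7–C8=C9–C10–C1), and the exocyclic carbon C14 on C8 is esterified by vanillic acid. C1 is an all-carbon quaternary centre carrying the angular methyl group and is the only stereocentre (R); it has no neighbouring stereocentre, so the problem is one of absolute configuration only. C4 carries the isopropyl group and forms with C5 a tetrasubstituted alkene at the ring fusion; the second alkene, C8=C9, is trisubstituted and not conjugated with the first. The fragile parts are the primary allylic ester (ionisation, SN2′ displacement, hydrolysis), the free phenol, and the two alkenes, which strong acid could move. The real difficulty is to create quaternary C1 enantioselectively in a hydrocarbon core with no heteroatom handle near it, and then to close a seven-membered ring with both alkenes in fixed positions. The feature exploited is that methyl-bearing C1 and isopropyl-bearing C4 are 1,4-related through C2–C3: C1–C5 plus one extra alkene carbon make up the para-substituted cyclohexene that 2-isopropylbutadiene and methacrolein give in a Diels–Alder reaction, and excising that extra carbon from the ring (it becomes C6) contracts the cyclohexene to ring A.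

## Logic of the disconnections

**Ester C14–O bond.** 20 is cut into 18 and 19. The allylic vanillate is the most labile part and is attached last, which separates the arene from the terpenoid core. The forward step must acylate with the carboxyl group of 19 and leave its phenol free, and must not ionise the allylic position; a redox condensation that activates the alcohol and uses the more acidic carboxyl group as nucleophile meets both demands.

**C8=C9 of ring B.** 18 is opened to 17. This is the one ring B bond whose formation needs no functional group other than the alkene that is wanted, so ring closure and alkene placement are a single, positionally unambiguous event. The bicycle becomes a cyclopentene with two chains. The forward metathesis must join a 1,1-disubstituted and a monosubstituted alkene into a seven-membered ring and ignore C4=C5 and the free hydroxyl. Closing the same bond by an intramolecular Horner–Wadsworth–Emmons reaction was weighed; it would need C14 as an ester, a phosphonate on C8 and a later hydride reduction, that is, more steps, and is not used.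

**C9=CH2 and the oxidation level of C9.** 17 is traced through 16 (and 15) to 14. The terminal alkene could not have survived ozonolysis, so C9 is carried as a nitrile, which tolerates ozone, amine and acid, ylides and the borane coupling and needs no protecting group. The forward reduction must stop at the aldimine stage and tolerate the free hydroxyl.

**C7–C8 bond.** 14 is cut through 13 into 11 and 12. The piece 12 brings C8, C14 with its oxygen and the methylidene carbon in one operation at the final oxidation level, so no later redox is needed at C14. The bond is made at C7 and not at allylic C6, so no allylic transposition can arise. The forward hydroboration must select the terminal vinyl carbon over C4=C5 and the nitrile, and the coupling must outrun β-hydride elimination.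

**C6=C7 bond.** 11 is cut to 10. C7 arrives as one carbon on the formyl carbon C6, and the later hydroboration turns C6 into the required methylene. The ylide must add to a flanked conjugated aldehyde without deprotonating next to the nitrile.

**C4=C5 bond and the C4/C6 reconnection.** 10 is opened to 9 and 9 is reconnected through 8 to 7. A tetrasubstituted cyclopentene carbaldehyde is the aldol condensation product of a 1,6-keto aldehyde, which is the cleaved form of a cyclohexene; this is the ring contraction that turns the para-substituted cyclohexene into ring A. The forward aldol must use the aldehyde as nucleophile (C5) and the hindered ketone as electrophile (C4); the reverse pairing would give an acylcyclopentene.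

**C10–C9 bond.** 7 is cut through 6 to 5. C10 leaves the cycloaddition as a formyl carbon but must become a methylene carrying C9; a reductive cyanation does both in one step. The forward step must add the isocyanide anion to a neopentyl aldehyde and open the intermediate instead of letting it aromatise.

**C1–C5 and C2–C3 bonds.** 5 is cut into 3 and 4. This is the step of greatest simplification: the only stereocentre and the six-membered ring come from two flat, achiral, acyclic partners. The forward step must select one enantioface of 4 and the para orientation. The two partners need no redesign: the formyl group of 4 is both the binding site for the boron acid and the future C10, and 3 carries the isopropyl group in its final form. The configuration of 5 was checked atom by atom against 20: (S)-C1 of 5 is (R)-C1 of 20, the descriptor changing only because the priorities change.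

**C4–isopropyl bond.** 3 is cut into 1 and 2, both commercial. The forward sp2–sp3 coupling must transfer the secondary alkyl group without isomerisation to n-propyl and without polymerising the diene.

## Other disconnections considered

**Alternative 1:** The cut is the C1–C5 bond of ring A, made by C–H insertion, which traces C1 with its methyl group and the C10–C9 chain to (S)-citronellol A3.
- Forward key step: A3 would be silylated, degraded at its alkene to an acid, extended to a β-keto ester and diazotised to diazo keto ester A2. Rh2(OAc)4 would then release N2, and the rhodium carbenoid at C5 would insert into the tertiary C1–H bond with retention to give cyclopentanone A1.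
- In favour: the absolute configuration of C1 comes from the chiral pool and does not depend on a catalyst, and on this point the alternative is the better plan. Ring A is made at its final size with no ring contraction, and C9 is present from the start at a useful oxidation level; both are points on which it is better. Five-membered ring formation at a tertiary C–H bond is the preferred insertion mode.
- Against: A2 needs about five steps from A3 and involves diazo intermediates. A1 has C4 as a ketone and C6 as an ester, so the isopropyl group and the C4=C5 alkene must still be installed (enol sulfonate formation and cross-coupling) and C6 must be reduced. Ring B must then be built from C6 and C9 by much the same work as in the chosen route.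
- Comparison: on structure, 5 already holds the isopropyl group and every ring A carbon, whereas A1 holds the C10–C9 chain. On mechanism, a stereospecific insertion is more certain than catalyst-controlled face selection. On step economy the chosen plan reaches 5 in two steps against about six for A1, and the work after A1 is at least equal, so the alternative should run to fifteen steps or more against eleven.

**Alternative 2:** The cut is the pair C1–C10 and C5–C9, followed by cleavage of C5–C9 again; the net effect is to form C1–C10 and both rings from the monocyclic enone A5.
- Forward key step: irradiation of A5 bound to a chiral oxazaborolidine activated by AlBr3 would give the tricyclic cyclobutyl acetate A4. Removal of the acetate would then trigger a retro-aldol (de Mayo-type) fragmentation to the hydroazulene dione A6.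
- In favour: the quaternary centre and the complete bicyclo[5.3.0] skeleton arise in two operations, which is better than the chosen plan in speed of skeleton building. Ring B needs no separate closure, and the carbonyl groups at C4 and C9 sit where handles are needed.
- Against: a 2,3-disubstituted cyclopentenone forming two adjacent quaternary carbons lies at the edge of the substrate range in which Lewis-acid-bound enones are known to react with high face selectivity. The unbound enone also absorbs light and would give racemic material, and the method asks for high catalyst loading at low temperature. After A6 two ketones must be told apart: C4 must become the isopropyl-bearing alkene by addition and dehydration towards C5 and not C3, and C9 must become C8(C14)=C9 by acylation at C8 and not C10, reduction and elimination.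
- Comparison: on structure the alternative is superior up to A6 and weaker afterwards, because the chosen route never has to differentiate like functional groups. On mechanism, an excited-state cycloaddition with a competing uncatalysed channel is less secure in enantioselectivity than a ground-state Lewis-acid-catalysed cycloaddition with negligible background. On step economy the two are about equal (twelve to fourteen steps against eleven).

**Alternative 3:** The cut is the pair C7–C8 and C8–C9: C8 with its ester carbon C14 is excised from ring B, leaving the six-membered hydrindenone A8.
- Forward key step: BF3·OEt2 would activate the C9 carbonyl of A8, ethyl diazoacetate A9 would add through its carbon (the future C8), and migration of C7 with loss of N2 would give the ring-expanded β-keto ester A7.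
- In favour: C14 on C8 and an oxygen on C9 arrive in one step, so the endgame (ketone reduction, dehydration into conjugation with the ester, hydride reduction, esterification) is short and regiochemically guided. On functional-group economy of the endgame the alternative is better, and it needs no medium-ring closure, which makes it at least the equal of the chosen plan on that point.
- Against: both candidates for migration, C7 and C10, are methylene groups, so selectivity rests only on the neopentyl character of C10, and multiple homologation is possible. The larger problem is A8 itself: it already holds the quaternary stereocentre, the tetrasubstituted isopropyl alkene and a ketone two carbons from the ring fusion, a pattern the usual enantioselective annulations do not deliver, so the stereochemical problem is moved and not solved.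
- Comparison: on structure the alternative ends better and begins worse. On mechanism a cationic 1,2-shift with two possible migrating groups is less certain than a metathesis that can close only one ring. On step economy a long enantioselective preparation of A8 would outweigh the three or four steps saved at the end.

Key step: step 2

Assumption: the (S)-proline-derived oxazaborolidinium salt is taken to expose the enal face that leads to (S)-5, in line with its behaviour towards other 2-substituted acroleins; should the sense prove opposite, the (R)-proline-derived salt is used and nothing else changes.

## Route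

Step 1
Reactants: 1 2-chlorobuta-1,3-diene; 2 isopropylmagnesium chloride
Product: 3 2-(propan-2-yl)buta-1,3-diene
Conditions: NiCl2(dppp) (1 mol %), Et2O, 0 °C → rt; fractional distillation
Reagents that add atoms: none
Why: Kumada–Corriu coupling: zerovalent nickel formed in the flask inserts into the vinylic C–Cl bond, and transmetallation with 2 followed by reductive elimination gives the 2-alkyl diene. The chelating dppp ligand makes reductive elimination faster than β-hydride elimination, so the secondary alkyl group should be transferred without isomerisation to n-propyl.

Step 2
Reactants: 3 2-(propan-2-yl)buta-1,3-diene; 4 methacrolein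
Product: 5 (1S)-1-methyl-4-(propan-2-yl)cyclohex-3-ene-1-carbaldehyde
Conditions: (S)-3,3-diphenyl-1-(2-methylphenyl)tetrahydro-1H,3H-pyrrolo[1,2-c][1,3,2]oxazaborole (20 mol %), HN(SO2CF3)2 (18 mol %), 3 (2.5 equiv), CH2Cl2, −78 → −40 °C
Reagents that add atoms: none
Why: The triflimide-protonated oxazaborolidine is a cationic boron Lewis acid that binds the formyl oxygen of 4 (the formyl C–H is held against the ring oxygen) and lowers the LUMO of the enal so that the cycloaddition runs at low temperature; the closest known reaction type is the chiral-Lewis-acid-catalysed Diels–Alder reaction of 2-substituted acroleins with 2-substituted butadienes. The cyclohexene is closed in one concerted, asynchronous, suprafacial [4+2] event in which C2–C3 is formed ahead of C1–C5. The one new stereocentre, quaternary C1, is fixed by the enantioface of the bound enal that the diene reaches: one face lies over an aryl group of the catalyst and the other is open. Because 3 has no substituent on its termini, endo and exo approach lead to the same product, so face selection alone decides the configuration. The step also needs para regioselectivity, which the substrate secures: the diene terminus next to the isopropyl-bearing carbon has the larger HOMO coefficient and pairs with the β-carbon of the enal, and Lewis-acid activation sharpens this preference. Excess 3 compensates for its volatility, and the thermal background reaction should be negligible below −40 °C.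

Step 3
Reactants: 5 (1S)-1-methyl-4-(propan-2-yl)cyclohex-3-ene-1-carbaldehyde
Product: 7 2-[(1S)-1-methyl-4-(propan-2-yl)cyclohex-3-en-1-yl]acetonitrile, via alkenyl formamide 6 (not isolated)
Conditions: TosMIC (1.1 equiv), KOtBu (2.2 equiv), DME, −50 °C; then MeOH, reflux
Reagents that add atoms: 4-methylbenzenesulfonylmethyl isocyanide (TosMIC), Cc1ccc(cc1)S(=O)(=O)C[N+]#[C-]
Why: Van Leusen reductive cyanation: the TosMIC anion adds to the non-enolisable aldehyde and cyclises to a 4-tosyl-2-oxazoline, which excess base opens to the alkenyl formamide 6. Methoxide then removes the formyl group as methyl formate and sulfinate is expelled, leaving C10 as a methylene and the new carbon C9 as a nitrile. C1 has no α-hydrogen and is not touched.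

Step 4
Reactants: 7 2-[(1S)-1-methyl-4-(propan-2-yl)cyclohex-3-en-1-yl]acetonitrile
Product: 9 (3R)-3-(cyanomethyl)-3,7-dimethyl-6-oxooctanal, via secondary ozonide 8 (not isolated)
Conditions: O3, CH2Cl2, −78 °C (to the end point of Sudan Red 7B); then PPh3, −78 °C → rt
Reagents that add atoms: ozone, [O-][O+]=O
Why: Ozonolysis of the only C=C bond (1,3-dipolar cycloaddition, cycloreversion and recombination to the secondary ozonide 8), followed by reduction of the peroxide with PPh3. The trisubstituted alkene gives ketone C4 and aldehyde C6, and the nitrile is inert to ozone.

Step 5
Reactants: 9 (3R)-3-(cyanomethyl)-3,7-dimethyl-6-oxooctanal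
Product: 10 2-[(1R)-2-formyl-1-methyl-3-(propan-2-yl)cyclopent-2-en-1-yl]acetonitrile
Conditions: piperidine (0.5 equiv), AcOH (0.5 equiv), toluene, 4 Å molecular sieves, rt → 70 °C
Reagents that add atoms: none
Why: Amine-catalysed intramolecular aldol condensation: the secondary amine condenses only with the aldehyde, and the enamine carbon C5 adds to ketone C4 in a 5-exo-trig closure helped by the gem-disubstituted C1; loss of water and hydrolysis give the conjugated enal. The hindered isopropyl ketone forms no enamine, which disfavours the reverse pairing of C3 with C6.

Step 6
Reactants: 10 2-[(1R)-2-formyl-1-methyl-3-(propan-2-yl)cyclopent-2-en-1-yl]acetonitrile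
Product: 11 2-[(1R)-2-ethenyl-1-methyl-3-(propan-2-yl)cyclopent-2-en-1-yl]acetonitrile
Conditions: Ph3PCH3Br (1.5 equiv), NaN(SiMe3)2 (1.4 equiv), THF, −78 → 0 °C
Reagents that add atoms: methyltriphenylphosphonium bromide, C[P+](c1ccccc1)(c1ccccc1)c1ccccc1.[Br-]
Why: Wittig methylenation of the conjugated aldehyde; the small non-stabilised ylide should add even to this flanked formyl group. With no excess base and low temperature the weakly acidic neopentyl methylene next to the nitrile is not deprotonated.

Step 7
Reactants: 11 2-[(1R)-2-ethenyl-1-methyl-3-(propan-2-yl)cyclopent-2-en-1-yl]acetonitrile; 12 2-bromoprop-2-en-1-ol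
Product: 14 2-[(1R)-2-[3-(hydroxymethyl)but-3-en-1-yl]-1-methyl-3-(propan-2-yl)cyclopent-2-en-1-yl]acetonitrile, via alkylborane 13 (not isolated)
Conditions: 9-BBN (1.3 equiv), THF, 0 °C → rt; then 12 (1.5 equiv), PdCl2(dppf) (5 mol %), AsPh3 (5 mol %), Cs2CO3 (3 equiv), DMF/H2O, rt → 45 °C
Reagents that add atoms: none
Why: Hydroboration puts boron on the terminal carbon C7 of the vinyl group (anti-Markovnikov); 9-BBN does not add to the tetrasubstituted C4=C5 and reduces nitriles only slowly. B-alkyl Suzuki–Miyaura coupling of the base-activated borane 13 with the vinyl bromide at zerovalent palladium then forms C7–C8, the wide-bite-angle dppf ligand letting reductive elimination outrun β-hydride elimination. The free hydroxyl of 12 is tolerated under the aqueous basic conditions.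

Step 8
Reactants: 14 2-[(1R)-2-[3-(hydroxymethyl)but-3-en-1-yl]-1-methyl-3-(propan-2-yl)cyclopent-2-en-1-yl]acetonitrile
Product: 16 2-[(1R)-2-[3-(hydroxymethyl)but-3-en-1-yl]-1-methyl-3-(propan-2-yl)cyclopent-2-en-1-yl]acetaldehyde, via aldimine 15 (not isolated)
Conditions: iBu2AlH (2.5 equiv), CH2Cl2, −78 → −20 °C; then aq. HCl (1 M), THF, 0 °C
Reagents that add atoms: water, O
Why: Partial reduction of a nitrile: one hydride adds to give the N-aluminated aldimine 15, which resists further reduction at low temperature and is hydrolysed to the aldehyde in the cold acidic work-up. The first equivalent of hydride is consumed by the hydroxyl group, and the isolated alkenes are inert.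

Step 9
Reactants: 16 2-[(1R)-2-[3-(hydroxymethyl)but-3-en-1-yl]-1-methyl-3-(propan-2-yl)cyclopent-2-en-1-yl]acetaldehyde
Product: 17 2-methylidene-4-[(5R)-5-methyl-5-(prop-2-en-1-yl)-2-(propan-2-yl)cyclopent-1-en-1-yl]butan-1-ol
Conditions: Ph3PCH3Br (3.0 equiv), KOtBu (2.8 equiv), THF, 0 °C → rt
Reagents that add atoms: methyltriphenylphosphonium bromide, C[P+](c1ccccc1)(c1ccccc1)c1ccccc1.[Br-]
Why: Wittig methylenation of the aliphatic aldehyde turns C9 into the terminal alkene needed for ring closure. One equivalent of ylide is spent on the hydroxyl group, and the neopentyl α-methylene enolises too slowly to compete.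

Step 10
Reactants: 17 2-methylidene-4-[(5R)-5-methyl-5-(prop-2-en-1-yl)-2-(propan-2-yl)cyclopent-1-en-1-yl]butan-1-ol
Product: 18 [(8aR)-8a-methyl-3-(propan-2-yl)-1,2,4,5,8,8a-hexahydroazulen-6-yl]methanol
Conditions: second-generation Grubbs catalyst, RuCl2(=CHPh)(H2IMes)(PCy3) (5 mol %), CH2Cl2 (0.005 M), 40 °C
Reagents that add atoms: none
Why: Ring-closing olefin metathesis: the ruthenium carbene loads on the monosubstituted C9 alkene and closes onto the 1,1-disubstituted C8 alkene through a metallacyclobutane, and loss of ethene drives the reaction. The tetrasubstituted C4=C5 is inert, and the quaternary C1 and the ring A alkene hold the two chains close, which favours the seven-membered ring over oligomers at high dilution. No stereocentre is formed and the ring alkene can only be cis.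

Step 11
Reactants: 18 [(8aR)-8a-methyl-3-(propan-2-yl)-1,2,4,5,8,8a-hexahydroazulen-6-yl]methanol; 19 vanillic acid
Product: 20 [(8aR)-8a-methyl-3-(propan-2-yl)-1,2,4,5,8,8a-hexahydroazulen-6-yl]methyl 4-hydroxy-3-methoxybenzoate
Conditions: PPh3 (1.2 equiv), DIAD (1.2 equiv), THF, 0 °C → rt
Reagents that add atoms: none
Why: Mitsunobu esterification: the betaine is protonated by the carboxylic acid, which is far more acidic than the phenol, and the carboxylate displaces the alkoxyphosphonium group at primary C14 by SN2. The phenol stays free, and nothing acidic or basic enough to move either alkene is present.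

## Compound list

1 | 2-chlorobuta-1,3-diene (chloroprene) | C=CC(Cl)=C | starting material
2 | isopropylmagnesium chloride | CC(C)[Mg]Cl | starting material
3 | 2-(propan-2-yl)buta-1,3-diene | CC(C)C(=C)C=C | intermediate
4 | methacrolein (2-methylprop-2-enal) | CC(=C)C=O | starting material
5 | (1S)-1-methyl-4-(propan-2-yl)cyclohex-3-ene-1-carbaldehyde | O=C[C@@]1(C)CCC(C(C)C)=CC1 | intermediate
6 | N-{2-[(1S)-1-methyl-4-(propan-2-yl)cyclohex-3-en-1-yl]-1-(4-methylbenzenesulfonyl)ethenyl}formamide (alkene geometry not defined) | O=CNC(=C[C@@]1(C)CCC(C(C)C)=CC1)S(=O)(=O)c1ccc(C)cc1 | intermediate (not isolated)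
7 | 2-[(1S)-1-methyl-4-(propan-2-yl)cyclohex-3-en-1-yl]acetonitrile | N#CC[C@@]1(C)CCC(C(C)C)=CC1 | intermediate
8 | 2-[4-methyl-1-(propan-2-yl)-7,8,9-trioxabicyclo[4.2.1]nonan-4-yl]acetonitrile (secondary ozonide of 7; quaternary carbon as in 7, bridgeheads as a mixture) | N#CC[C@@]1(C)CCC2(C(C)C)OOC(C1)O2 | intermediate (not isolated)
9 | (3R)-3-(cyanomethyl)-3,7-dimethyl-6-oxooctanal | N#CC[C@@](CC=O)(C)CCC(=O)C(C)C | intermediate
10 | 2-[(1R)-2-formyl-1-methyl-3-(propan-2-yl)cyclopent-2-en-1-yl]acetonitrile | N#CC[C@@]1(C)CCC(C(C)C)=C1C=O | intermediate
11 | 2-[(1R)-2-ethenyl-1-methyl-3-(propan-2-yl)cyclopent-2-en-1-yl]acetonitrile | N#CC[C@@]1(C)CCC(C(C)C)=C1C=C | intermediate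
12 | 2-bromoprop-2-en-1-ol | OCC(Br)=C | starting material
13 | 2-[(1R)-2-[2-(9-borabicyclo[3.3.1]nonan-9-yl)ethyl]-1-methyl-3-(propan-2-yl)cyclopent-2-en-1-yl]acetonitrile | N#CC[C@@]1(C)CCC(C(C)C)=C1CCB2C3CCCC2CCC3 | intermediate (not isolated)
14 | 2-[(1R)-2-[3-(hydroxymethyl)but-3-en-1-yl]-1-methyl-3-(propan-2-yl)cyclopent-2-en-1-yl]acetonitrile | N#CC[C@@]1(C)CCC(C(C)C)=C1CCC(=C)CO | intermediate
15 | 4-[(5R)-5-(2-iminoethyl)-5-methyl-2-(propan-2-yl)cyclopent-1-en-1-yl]-2-methylidenebutan-1-ol (present in the flask as its N,O-aluminated form) | N=CC[C@@]1(C)CCC(C(C)C)=C1CCC(=C)CO | intermediate (not isolated)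
16 | 2-[(1R)-2-[3-(hydroxymethyl)but-3-en-1-yl]-1-methyl-3-(propan-2-yl)cyclopent-2-en-1-yl]acetaldehyde | O=CC[C@@]1(C)CCC(C(C)C)=C1CCC(=C)CO | intermediate
17 | 2-methylidene-4-[(5R)-5-methyl-5-(prop-2-en-1-yl)-2-(propan-2-yl)cyclopent-1-en-1-yl]butan-1-ol | C=CC[C@@]1(C)CCC(C(C)C)=C1CCC(=C)CO | intermediate
18 | [(8aR)-8a-methyl-3-(propan-2-yl)-1,2,4,5,8,8a-hexahydroazulen-6-yl]methanol | OCC1=CC[C@@]2(C)CCC(C(C)C)=C2CC1 | intermediate
19 | vanillic acid (4-hydroxy-3-methoxybenzoic acid) | COc1cc(C(=O)O)ccc1O | starting material
20 | [(8aR)-8a-methyl-3-(propan-2-yl)-1,2,4,5,8,8a-hexahydroazulen-6-yl]methyl 4-hydroxy-3-methoxybenzoate | COc1cc(C(=O)OCC2=CC[C@@]3(C)CCC(C(C)C)=C3CC2)ccc1O | target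

## Step count and least certain steps

Total step count: 11. Longest linear sequence: 11 steps (from 1 to 20; 4, 12 and 19 enter as purchased materials).

**Step 2 (key step).** The most likely failure is erosion of enantioface selectivity. The bound enal can react through two conformers that expose opposite faces, and any cycloaddition promoted by free acid is racemic; the strong acid may also oligomerise the diene, and a little of the meta regioisomer may form. Fallback: setting out from 3 and 4, the cycloaddition would be run with an achiral Lewis acid (EtAlCl2, CH2Cl2, −78 °C) to give the racemic aldehyde F1. F1 would be condensed with (1R,2R)-N,N′-dimethyl-1,2-diphenylethane-1,2-diamine to a pair of diastereomeric imidazolidines, from which the one with (S)-configured C1, aminal F2, would be separated by chromatography or crystallisation. Mild aqueous acid would then cleave F2 and return the route at 5. Because C1 is quaternary, nothing can epimerise during this resolution.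

**Step 5.** The neopentyl enamine carbon C5 must attack a hindered isopropyl ketone. If this cyclisation is slow, intermolecular condensation of the aldehyde or attack of the ketone enol on the iminium ion (the reverse pairing, leading to an acylcyclopentene) may take over. Fallback: setting out from 9, the nucleophile would be fixed beforehand by condensing the aldehyde alone with pyrrolidine (K2CO3, 0 °C) to the enamine F3. The ketone would then be activated with TiCl4 (CH2Cl2, −78 °C) so that F3 adds to it, and hydrolysis would give the β-hydroxy aldehyde F4. F4 would be dehydrated in a separate base-driven step (MsCl, Et3N) into conjugation, returning at 10. Addition and elimination are thus decoupled, and no ketone-derived nucleophile is ever generated.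

**Step 3.** The oxazoline intermediate may aromatise to an oxazole by loss of sulfinate instead of opening to 6, and methanolysis of 6 may be incomplete. Fallback: setting out from 5, a Wittig reaction with methoxymethylidenetriphenylphosphorane would give the enol ether F5. Aqueous acid would hydrolyse F5 to the homologous aldehyde F6, which would be converted with NH2OH·HCl/NaOAc into the oxime F7 and dehydrated (Ac2O, heat) to return at 7.

**Step 7.** Hydroboration of a vinyl group that is conjugated and flanked by two fully substituted carbons may be slow or incomplete, and in the coupling the alkylborane may suffer protodeboronation or β-hydride elimination after transmetallation. Fallback: setting out from 11, the borane 13 would be oxidised (NaOH, H2O2) to the primary alcohol F8 and converted with PPh3, I2 and imidazole into the iodide F9. Zinc insertion (Zn, LiCl, THF) would give the alkylzinc iodide F10, which tolerates the nitrile. F10 would be joined to 12 (first deprotonated with one equivalent of MeMgCl) in a Negishi coupling catalysed by Pd(OAc)2 and SPhos, returning at 14. The organometallic is then a defined, titratable reagent and no longer a species made and used in one pot.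

**Step 11.** The phenol may be alkylated by a second activated alcohol, some SN2′ transposition may occur, and the polar by-products may be hard to remove from a product of similar polarity. Fallback: setting out from 19, the phenol would be acetylated (Ac2O, pyridine) to 4-acetoxy-3-methoxybenzoic acid F11. F11 would be coupled with 18 using EDC·HCl and DMAP to the acetate-protected ester F12, and the aryl acetate would be removed selectively by aminolysis with pyrrolidine (CH2Cl2, 0 °C), which leaves the benzoate ester intact, returning at 20.

## Further compounds

F1 | step 2 | racemic 1-methyl-4-(propan-2-yl)cyclohex-3-ene-1-carbaldehyde | O=CC1(C)CCC(C(C)C)=CC1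
F2 | step 2 | (4R,5R)-1,3-dimethyl-2-[(1S)-1-methyl-4-(propan-2-yl)cyclohex-3-en-1-yl]-4,5-diphenylimidazolidine | CN1[C@H](c2ccccc2)[C@@H](c2ccccc2)N(C)C1[C@@]3(C)CCC(C(C)C)=CC3
F3 | step 5 | (3R)-3,7-dimethyl-6-oxo-3-[(E)-2-(pyrrolidin-1-yl)ethenyl]octanenitrile | N#CC[C@@](/C=C/N1CCCC1)(C)CCC(=O)C(C)C
F4 | step 5 | 2-[2-formyl-3-hydroxy-1-methyl-3-(propan-2-yl)cyclopentyl]acetonitrile (quaternary carbon as in 10; the two new centres not assigned) | N#CC[C@@]1(C)CCC(O)(C(C)C)C1C=O
F5 | step 3 | (4S)-4-(2-methoxyethenyl)-4-methyl-1-(propan-2-yl)cyclohex-1-ene (E/Z mixture) | COC=C[C@@]1(C)CCC(C(C)C)=CC1
F6 | step 3 | 2-[(1S)-1-methyl-4-(propan-2-yl)cyclohex-3-en-1-yl]acetaldehyde | O=CC[C@@]1(C)CCC(C(C)C)=CC1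
F7 | step 3 | N-{2-[(1S)-1-methyl-4-(propan-2-yl)cyclohex-3-en-1-yl]ethylidene}hydroxylamine | ON=CC[C@@]1(C)CCC(C(C)C)=CC1
F8 | step 7 | 2-[(1R)-2-(2-hydroxyethyl)-1-methyl-3-(propan-2-yl)cyclopent-2-en-1-yl]acetonitrile | N#CC[C@@]1(C)CCC(C(C)C)=C1CCO
F9 | step 7 | 2-[(1R)-2-(2-iodoethyl)-1-methyl-3-(propan-2-yl)cyclopent-2-en-1-yl]acetonitrile | N#CC[C@@]1(C)CCC(C(C)C)=C1CCI
F10 | step 7 | {2-[(5R)-5-(cyanomethyl)-5-methyl-2-(propan-2-yl)cyclopent-1-en-1-yl]ethyl}(iodo)zinc | N#CC[C@@]1(C)CCC(C(C)C)=C1CC[Zn]I
F11 | step 11 | 4-acetoxy-3-methoxybenzoic acid | COc1cc(C(=O)O)ccc1OC(C)=O
F12 | step 11 | [(8aR)-8a-methyl-3-(propan-2-yl)-1,2,4,5,8,8a-hexahydroazulen-6-yl]methyl 4-acetoxy-3-methoxybenzoate | COc1cc(C(=O)OCC2=CC[C@@]3(C)CCC(C(C)C)=C3CC2)ccc1OC(C)=O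
A1 | alternative 1 | ethyl 2-[2-(tert-butyldimethylsilyloxy)ethyl]-2-methyl-5-oxocyclopentane-1-carboxylate (quaternary centre as in the target; ester trans to the side chain) | CCOC(=O)[C@H]1C(=O)CC[C@]1(C)CCO[Si](C)(C)C(C)(C)C
A2 | alternative 1 | ethyl (6S)-8-(tert-butyldimethylsilyloxy)-2-diazo-6-methyl-3-oxooctanoate | CCOC(=O)C(=[N+]=[N-])C(=O)CC[C@H](C)CCO[Si](C)(C)C(C)(C)C
A3 | alternative 1 | (S)-citronellol | OCC[C@@H](C)CCC=C(C)C
A4 | alternative 2 | tricyclic cyclobutyl acetate photoadduct (cis-anti-cis 5-4-5 ring system; quaternary centre as in the target) | C[C@]12CCC(=O)[C@]13CCC[C@]3(OC(C)=O)C2
A5 | alternative 2 | 5-(2-methyl-5-oxocyclopent-1-en-1-yl)pent-1-en-2-yl acetate | CC1=C(CCCC(=C)OC(C)=O)C(=O)CC1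
A6 | alternative 2 | 3a-methyloctahydroazulene-1,5-dione (quaternary centre as in the target; ring-fusion hydrogen not assigned) | C[C@]12CCC(=O)C1CCCC(=O)C2
A7 | alternative 3 | ethyl 7-hydroxy-3-isopropyl-8a-methyl-1,2,4,5,8,8a-hexahydroazulene-6-carboxylate (β-keto ester as its enol; quaternary centre as in the target) | CCOC(=O)C1=C(O)C[C@@]2(C)CCC(C(C)C)=C2CC1
A8 | alternative 3 | 3-isopropyl-7a-methyl-1,2,4,5,7,7a-hexahydro-6H-inden-6-one (quaternary centre as in the target) | O=C1CCC2=C(C(C)C)CC[C@]2(C)C1
A9 | alternative 3 | ethyl diazoacetate | CCOC(=O)C=[N+]=[N-]
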